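**Retrosynthetic overview**
1. The tropolone ring is closed last: 15 ⇒ (−)-ECG 12 (benzo ring and the flavan on C1) + 11, the 2',3',4'-trihydroxy-B-ring isomer of EGCG (C5–C9 and the flavan on C7; one ring carbon leaves as CO2).
2. 11 ⇒ galloylation and debenzylation of the cis-(2R,3R)-flavan-3-ol 8 ⇒ racemic flavan-3-one 7; one dynamic kinetic resolution sets both stereocentres.
3. Key C–C bond, C4–C4a of 7: an α-oxo gold carbene (α-keto cation, i.e. enolonium equivalent) made from terminal alkyne 5 attacks the phloroglucinol ring; both carbons are nucleophilic in normal polarity.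
4. 5 ⇒ phenol 4 + propargylic alcohol 3 (Mitsunobu) ⇒ aldehyde 2 + ethynyl Grignard.
5. Ring order: pyranone ring of the new flavan (step 4), then the seven-membered ring (step 8); all benzene rings are bought.

Assumption: the SMILES is taken literally, so the flavan on the tropolone ring sits on C7, next to the C6–OH carbon (a positional isomer of natural theaflavin 3,3'-digallate, which carries it on C8).

**Step 1**
Reactants: 1 2,3,4-trihydroxybenzaldehyde
Product: 2 2,3,4-tris(benzyloxy)benzaldehyde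
Conditions: BnBr (3.6 equiv), K2CO3 (4 equiv), DMF, 60 °C
Reagents that add atoms: benzyl bromide, BrCc1ccccc1
Why: Williamson ether synthesis; carbonate in DMF alkylates all three phenols, including the hydrogen-bonded 2-OH, and leaves the aldehyde untouched.

**Step 2**
Reactants: 2 2,3,4-tris(benzyloxy)benzaldehyde
Product: 3 (±)-1-[2,3,4-tris(benzyloxy)phenyl]prop-2-yn-1-ol
Conditions: HC≡CMgBr (1.3 equiv), THF, 0 °C to rt; then sat. aq. NH4Cl
Reagents that add atoms: ethynylmagnesium bromide, C#C[Mg]Br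
Why: Grignard 1,2-addition to the aldehyde; the carbinol centre is left racemic on purpose because it becomes the epimerisable C2 of ketone 7 and is fixed only in step 5.

**Step 3**
Reactants: 3 (±)-1-[2,3,4-tris(benzyloxy)phenyl]prop-2-yn-1-ol; 4 3,5-bis(benzyloxy)phenol
Product: 5 (±)-1,2,3-tris(benzyloxy)-4-{1-[3,5-bis(benzyloxy)phenoxy]prop-2-yn-1-yl}benzene
Conditions: PPh3 (1.5 equiv), DIAD (1.5 equiv), toluene, 0 °C to rt
Reagents that add atoms: none
Why: Mitsunobu etherification; the phenol (pKa about 9.5) is acidic enough to be O-alkylated by the activated benzylic/propargylic alcohol, and the configuration at this carbon does not matter at this stage.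

**Step 4 (key step)**
Reactants: 5 (±)-1,2,3-tris(benzyloxy)-4-{1-[3,5-bis(benzyloxy)phenoxy]prop-2-yn-1-yl}benzene
Product: 7 (±)-5,7-bis(benzyloxy)-2-[2,3,4-tris(benzyloxy)phenyl]chroman-3-one, via alpha-oxo gold carbene 6 (not isolated)
Conditions: Me4tBuXPhosAuNTf2 (5 mol %), 2,6-dichloropyridine N-oxide (1.3 equiv, slow addition), DCE (0.05 M), rt
Reagents that add atoms: 2,6-dichloropyridine N-oxide, [O-][n+]1c(Cl)cccc1Cl
Why: Gold-catalysed alkyne oxidation followed by intramolecular Friedel–Crafts-type carbene arylation (the known aryl propargyl ether to chroman-3-one reaction, here extended to a 1-aryl-substituted ether): the N-oxide attacks the internal carbon of the gold-activated terminal alkyne and N–O cleavage gives carbene 6, an α-keto cation (enolonium) equivalent, whose α-carbon is captured by the highly nucleophilic ortho carbon of the phloroglucinol ether ring in a six-membered closure, forming C4–C4a; C2 stays racemic.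

**Step 5**
Reactants: 7 (±)-5,7-bis(benzyloxy)-2-[2,3,4-tris(benzyloxy)phenyl]chroman-3-one
Product: 8 (2R,3R)-5,7-bis(benzyloxy)-2-[2,3,4-tris(benzyloxy)phenyl]chroman-3-ol (2,3-cis)
Conditions: RuCl2[(R)-Xyl-SDP][(S,S)-DPEN] (1 mol %), KOtBu (20 mol %), H2 (50 atm), iPrOH/toluene 3:1, rt
Reagents that add atoms: none
Why: Proposed new method: asymmetric hydrogenation with dynamic kinetic resolution, in which the C2–H of 7 (α to C=O, benzylic and α-oxygenated) epimerises quickly under KOtBu while the chiral Ru–H/N–H catalyst reduces one ketone enantiomer faster and delivers hydride anti to the 2-aryl group, so C2 and C3 are set together as cis-(2R,3R); the closest known reaction is the Ru-diphosphine/diamine DKR hydrogenation of racemic 2-arylcyclohexanones to cis-2-arylcyclohexanols, and the catalyst hand is chosen by that analogy, so the mirror-image catalyst is used if the first run gives the antipode.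

**Step 6**
Reactants: 8 (2R,3R)-5,7-bis(benzyloxy)-2-[2,3,4-tris(benzyloxy)phenyl]chroman-3-ol; 9 3,4,5-tris(benzyloxy)benzoic acid
Product: 10 (2R,3R)-5,7-bis(benzyloxy)-2-[2,3,4-tris(benzyloxy)phenyl]chroman-3-yl 3,4,5-tris(benzyloxy)benzoate
Conditions: DCC (1.5 equiv), DMAP (0.3 equiv), CH2Cl2, rt
Reagents that add atoms: none
Why: Steglich esterification acylates the hindered axial 3-OH as in standard catechin gallate syntheses and breaks no bond at either stereocentre.

**Step 7**
Reactants: 10 (2R,3R)-5,7-bis(benzyloxy)-2-[2,3,4-tris(benzyloxy)phenyl]chroman-3-yl 3,4,5-tris(benzyloxy)benzoate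
Product: 11 (2R,3R)-5,7-dihydroxy-2-(2,3,4-trihydroxyphenyl)chroman-3-yl 3,4,5-trihydroxybenzoate
Conditions: H2 (1 atm), 20% Pd(OH)2/C, THF/MeOH 1:1, rt; filtered under Ar and used at once
Reagents that add atoms: none
Why: Hydrogenolysis of all eight benzyl ethers with Pearlman's catalyst under neutral conditions, which spares the aryl ester and the C2–O1 bond as with EGCG-type substrates, so the stereocentres are unchanged.

**Step 8**
Reactants: 11 (2R,3R)-5,7-dihydroxy-2-(2,3,4-trihydroxyphenyl)chroman-3-yl 3,4,5-trihydroxybenzoate; 12 (−)-epicatechin 3-O-gallate (ECG)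
Product: 15 target benzotropolone digallate CNP0283148.1, via ECG ortho-quinone 13 (not isolated), via bicyclo[3.2.1]octane adduct 14 (not isolated)
Conditions: 12 (2 equiv), horseradish peroxidase, H2O2 (3 equiv, in portions), acetone/pH 5 citrate–phosphate buffer 1:10, rt, 1 h; Sephadex LH-20 then prep-HPLC
Reagents that add atoms: none
Why: Biomimetic purpurogallin/theaflavin-type oxidative benzotropolone annulation: the normally nucleophilic catechol ring of 12 is turned into electrophilic quinone 13, C5'' of the 2,3,4-trihydroxyphenyl ring of 11 (ortho and para to OH) adds to C6' of 13, further oxidation and attack of C5' on the central carbonyl give bridged adduct 14, and oxidative opening expels the one-carbon bridge as CO2, which leaves the flavan next to the tropolone C–OH carbon; the four flavan stereocentres are not touched.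

**Compound list**
1 | 2,3,4-trihydroxybenzaldehyde | O=Cc1ccc(O)c(O)c1O | starting material
2 | 2,3,4-tris(benzyloxy)benzaldehyde | O=Cc1ccc(OCc2ccccc2)c(OCc2ccccc2)c1OCc1ccccc1 | intermediate
3 | (±)-1-[2,3,4-tris(benzyloxy)phenyl]prop-2-yn-1-ol (racemic) | C#CC(O)c1ccc(OCc2ccccc2)c(OCc2ccccc2)c1OCc1ccccc1 | intermediate
4 | 3,5-bis(benzyloxy)phenol | Oc1cc(OCc2ccccc2)cc(OCc2ccccc2)c1 | starting material
5 | (±)-1,2,3-tris(benzyloxy)-4-{1-[3,5-bis(benzyloxy)phenoxy]prop-2-yn-1-yl}benzene (racemic) | C#CC(Oc1cc(OCc2ccccc2)cc(OCc2ccccc2)c1)c1ccc(OCc2ccccc2)c(OCc2ccccc2)c1OCc1ccccc1 | intermediate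
6 | cationic α-oxo gold carbene [Me4tBuXPhos-Au=CH-C(=O)-CH(OAr)Ar']+ NTf2− from 5 (racemic) | CC(C)c1cc(C(C)C)c(c(C(C)C)c1)-c1c(C)c(C)c(C)c(C)c1[P+](C(C)(C)C)(C(C)(C)C)[Au]=CC(=O)C(Oc1cc(OCc2ccccc2)cc(OCc2ccccc2)c1)c1ccc(OCc2ccccc2)c(OCc2ccccc2)c1OCc1ccccc1.FC(F)(F)S(=O)(=O)[N-]S(=O)(=O)C(F)(F)F | intermediate (not isolated)
7 | (±)-5,7-bis(benzyloxy)-2-[2,3,4-tris(benzyloxy)phenyl]chroman-3-one (racemic) | O=C1Cc2c(OCc3ccccc3)cc(OCc3ccccc3)cc2OC1c1ccc(OCc2ccccc2)c(OCc2ccccc2)c1OCc1ccccc1 | intermediate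
8 | (2R,3R)-5,7-bis(benzyloxy)-2-[2,3,4-tris(benzyloxy)phenyl]chroman-3-ol | O[C@@H]1Cc2c(OCc3ccccc3)cc(OCc3ccccc3)cc2O[C@@H]1c1ccc(OCc2ccccc2)c(OCc2ccccc2)c1OCc1ccccc1 | intermediate
9 | 3,4,5-tris(benzyloxy)benzoic acid | OC(=O)c1cc(OCc2ccccc2)c(OCc2ccccc2)c(OCc2ccccc2)c1 | starting material
10 | (2R,3R)-5,7-bis(benzyloxy)-2-[2,3,4-tris(benzyloxy)phenyl]chroman-3-yl 3,4,5-tris(benzyloxy)benzoate | O=C(O[C@@H]1Cc2c(OCc3ccccc3)cc(OCc3ccccc3)cc2O[C@@H]1c1ccc(OCc2ccccc2)c(OCc2ccccc2)c1OCc1ccccc1)c1cc(OCc2ccccc2)c(OCc2ccccc2)c(OCc2ccccc2)c1 | intermediate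
11 | (2R,3R)-5,7-dihydroxy-2-(2,3,4-trihydroxyphenyl)chroman-3-yl 3,4,5-trihydroxybenzoate | O=C(O[C@@H]1Cc2c(O)cc(O)cc2O[C@@H]1c1ccc(O)c(O)c1O)c1cc(O)c(O)c(O)c1 | intermediate
12 | (−)-epicatechin 3-O-gallate, (2R,3R) | O=C(O[C@@H]1Cc2c(O)cc(O)cc2O[C@@H]1c1ccc(O)c(O)c1)c1cc(O)c(O)c(O)c1 | starting material
13 | ECG ortho-quinone: (2R,3R)-2-(3,4-dioxocyclohexa-1,5-dien-1-yl)-5,7-dihydroxychroman-3-yl 3,4,5-trihydroxybenzoate | O=C(O[C@@H]1Cc2c(O)cc(O)cc2O[C@@H]1C1=CC(=O)C(=O)C=C1)c1cc(O)c(O)c(O)c1 | intermediate (not isolated)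
14 | benzo-fused bicyclo[3.2.1]octenedione adduct: catechol ring of ECG joined at C6' to the bridgehead C–H and at C5' to the bridgehead C–OH of the former trihydroxyphenyl ring of 11, one-carbon C=O bridge, enone carrying the second flavan; bridgehead configuration not defined | O=C(O[C@@H]1Cc2c(O)cc(O)cc2O[C@@H]1c1cc(O)c(O)c3c1C4C=C([C@H]5Oc6cc(O)cc(O)c6C[C@H]5OC(=O)c5cc(O)c(O)c(O)c5)C(=O)C3(O)C4=O)c1cc(O)c(O)c(O)c1 | intermediate (not isolated)
15 | (2R,3R)-2-{1-[(2R,3R)-5,7-dihydroxy-3-(3,4,5-trihydroxybenzoyloxy)chroman-2-yl]-3,4,6-trihydroxy-5-oxo-5H-benzo[7]annulen-7-yl}-5,7-dihydroxychroman-3-yl 3,4,5-trihydroxybenzoate (CNP0283148.1) | O=C(O[C@@H]1Cc2c(O)cc(O)cc2O[C@@H]1c1ccc2c([C@H]3Oc4cc(O)cc(O)c4C[C@H]3OC(=O)c3cc(O)c(O)c(O)c3)cc(O)c(O)c2c(=O)c1O)c1cc(O)c(O)c(O)c1 | target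

**Totals**
Total steps: 8. Longest linear sequence: 8 (1 → 2 → 3 → 5 → 7 → 8 → 10 → 11 → 15); compounds 4, 9 and 12 are bought and enter in steps 3, 6 and 8.

**Three steps most likely to fail, with fallbacks**

Step 4 (gold oxidation and cyclisation). The risks are 6-endo hydroarylation of the electron-rich ring to the chromene, ionisation of the doubly activated propargylic C–O bond, and double oxidation of the carbene. The fallback sets out from 5 and returns at 7, turning the competing hydroarylation into the route. PtCl2 (5 mol %) in toluene at 80 °C cyclises 5 to (±)-5,7-bis(benzyloxy)-2-[2,3,4-tris(benzyloxy)phenyl]-2H-chromene F1. Hydroboration–oxidation (BH3·THF, then NaOH/H2O2) places oxygen on C3 and gives the racemic 2,3-trans-flavan-3-ol F2. Dess–Martin periodinane in CH2Cl2 then gives ketone 7.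

Step 5 (DKR hydrogenation). The risks are slow C2 epimerisation, low enantioselectivity on this new substrate class, and base-induced decomposition of the flavan-3-one. The fallback sets out from 7 and returns at 8 and replaces catalytic DKR by substrate-controlled reduction plus classical resolution. L-Selectride in THF at −78 °C attacks anti to the 2-aryl group and gives the racemic cis alcohol, which is 8 together with its enantiomer, the (2S,3S)-alcohol F3. Esterification of this racemate with (S)-O-methylmandelic acid (DCC, DMAP) gives the diastereomeric (2R,3R)-flavanyl (S)-O-methylmandelate F4 and (2S,3S)-flavanyl (S)-O-methylmandelate F5. These are separated by chromatography or crystallisation, and K2CO3/MeOH cleaves F4 to 8.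

Step 8 (oxidative annulation). The risks are self-condensation of 11, which has two adjacent free ring CH positions and can also act as the benzo partner, A-ring attack on quinones, and over-oxidation. The fallback sets out from 11 and 12 and returns at 15 and replaces the one-pot enzymatic co-oxidation by a stepwise sequence in which 11 never meets free oxidant. ECG 12 alone is oxidised with o-chloranil in MeCN/THF at −40 °C to quinone 13 (2.2 equiv). Compound 11 (1 equiv) is added at −40 to 0 °C; one equivalent of 13 acts as the electrophile and the second as the oxidant, giving adduct 14, which is isolated on Sephadex LH-20. Adduct 14 is then opened and decarboxylated separately with H2O2 (1 equiv) in MeCN/pH 7 buffer to give 15.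

**Further compounds**
F1 | step 4 | (±)-5,7-bis(benzyloxy)-2-[2,3,4-tris(benzyloxy)phenyl]-2H-chromene (racemic) | C1=Cc2c(OCc3ccccc3)cc(OCc3ccccc3)cc2OC1c1ccc(OCc2ccccc2)c(OCc2ccccc2)c1OCc1ccccc1
F2 | step 4 | (±)-2,3-trans-5,7-bis(benzyloxy)-2-[2,3,4-tris(benzyloxy)phenyl]chroman-3-ol (racemic, 2R,3S enantiomer drawn) | O[C@H]1Cc2c(OCc3ccccc3)cc(OCc3ccccc3)cc2O[C@@H]1c1ccc(OCc2ccccc2)c(OCc2ccccc2)c1OCc1ccccc1
F3 | step 5 | (2S,3S)-5,7-bis(benzyloxy)-2-[2,3,4-tris(benzyloxy)phenyl]chroman-3-ol | O[C@H]1Cc2c(OCc3ccccc3)cc(OCc3ccccc3)cc2O[C@H]1c1ccc(OCc2ccccc2)c(OCc2ccccc2)c1OCc1ccccc1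
F4 | step 5 | (2R,3R)-5,7-bis(benzyloxy)-2-[2,3,4-tris(benzyloxy)phenyl]chroman-3-yl (S)-2-methoxy-2-phenylacetate | CO[C@H](C(=O)O[C@@H]1Cc2c(OCc3ccccc3)cc(OCc3ccccc3)cc2O[C@@H]1c1ccc(OCc2ccccc2)c(OCc2ccccc2)c1OCc1ccccc1)c1ccccc1
F5 | step 5 | (2S,3S)-5,7-bis(benzyloxy)-2-[2,3,4-tris(benzyloxy)phenyl]chroman-3-yl (S)-2-methoxy-2-phenylacetate | CO[C@H](C(=O)O[C@H]1Cc2c(OCc3ccccc3)cc(OCc3ccccc3)cc2O[C@H]1c1ccc(OCc2ccccc2)c(OCc2ccccc2)c1OCc1ccccc1)c1ccccc1
F0 | step 8 | none | none
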